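**Retrosynthetic overview**

1. The target is an (R)-2H-chromene. Ring A carries the C8 hydroxyl and, at C5, the dihydrochalcone chain. C2, the only stereocentre, carries methyl and the (E)-4-hydroxy-4-methylpent-2-enyl chain.
2. Late disconnections: the C5–CH2 bond by Mizoroki–Heck reaction of a C5 bromide with an aryl vinyl carbinol, which gives the saturated ketone directly; the side chain from a C2–CH2CH2OSi handle by oxidation, Wittig olefination and double methyl addition.
3. Key disconnection: C4–C4a, by gold-catalysed 6-endo hydroarylation of an (R)-tertiary aryl propargyl ether. The feature used is that the C8 oxygen of ring A occupies one of the two carbons ortho to O1, so only C4a can attack the ethynyl group; the O1–C2 bond is already in place and is never broken, so C2 is carried through unchanged.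
4. C2 is set earlier by palladium-catalysed asymmetric allylic etherification of the mono-SEM catechol with an (E)-3,3-disubstituted allyl carbonate; the vinyl group is then turned into ethynyl by ozonolysis and Ohira–Bestmann homologation.
5. Ring order: both benzene rings are bought; the pyran ring is the only ring formed (step 9).

Key step: step 9

Assumption: the (1R,2R)-diphosphine is taken to deliver the (R)-ether in step 6; the sense of induction with (E)-3,3-disubstituted allyl carbonates is not certain and is to be confirmed on the product of step 6, the (1S,2S)-ligand being used in the same way if the (S)-ether is found.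

**Route**

Step 1
Reactants: 1 5-bromo-2-hydroxybenzaldehyde
Product: 2 5-bromo-2-{[2-(trimethylsilyl)ethoxy]methoxy}benzaldehyde
Conditions: NaH, SEMCl, THF/DMF, 0 °C to rt
Reagents that add atoms: 2-(trimethylsilyl)ethoxymethyl chloride (SEMCl), C[Si](C)(C)CCOCCl
Why: Williamson-type O-alkylation of the phenoxide by the reactive chloromethyl ether gives the SEM acetal, which masks the future C8 oxygen through the later basic, oxidative and organometallic steps, cannot migrate between the catechol oxygens and can be removed at the end with fluoride instead of acid.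

Step 2
Reactants: 2 5-bromo-2-{[2-(trimethylsilyl)ethoxy]methoxy}benzaldehyde
Product: 4 5-bromo-2-{[2-(trimethylsilyl)ethoxy]methoxy}phenol, via aryl formate 3 (not isolated)
Conditions: mCPBA, CH2Cl2, 0 °C to rt; aq NaHCO3 wash; then K2CO3 (cat.), MeOH, rt
Reagents that add atoms: 3-chloroperoxybenzoic acid (mCPBA), O=C(OO)c1cccc(Cl)c1
Why: Baeyer–Villiger (Dakin-type) oxidation, in which the electron-rich ortho-alkoxyaryl group migrates in the Criegee intermediate to give the aryl formate, and base-catalysed methanolysis then frees the phenol that becomes O1.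

Step 3
Reactants: 5 but-3-yn-1-ol
Product: 6 (but-3-yn-1-yloxy)(tert-butyl)diphenylsilane
Conditions: TBDPSCl, imidazole, CH2Cl2, 0 °C to rt
Reagents that add atoms: tert-butyl(chloro)diphenylsilane (TBDPSCl), CC(C)(C)[Si](Cl)(c1ccccc1)c1ccccc1
Why: Standard silylation of a primary alcohol through the N-silylimidazolium; TBDPS is preferred to smaller silyl groups because its hindered, weakly basic ether oxygen is least likely to add to the gold-activated alkyne in step 9 and it survives K2CO3/MeOH.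

Step 4
Reactants: 6 (but-3-yn-1-yloxy)(tert-butyl)diphenylsilane
Product: 9 (2E)-5-[(tert-butyldiphenylsilyl)oxy]-3-methylpent-2-en-1-ol, via alkenyldimethylalane 7 (not isolated), via lithium alkenylalanate 8 (not isolated)
Conditions: Me3Al, Cp2ZrCl2 (cat.), CH2Cl2, 0 °C to rt; volatiles removed; n-BuLi, THF/hexane, −78 °C; (CH2O)n, −78 °C to rt; H2O
Reagents that add atoms: trimethylaluminium, C[Al](C)C; paraformaldehyde (as formaldehyde), C=O; n-butyllithium, CCCC[Li] (its butyl group is held only in intermediate 8)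
Why: Negishi zirconium-catalysed carboalumination adds CH3 and Al syn across the terminal alkyne with Al on the terminal carbon, which fixes the (E)-trisubstituted alkene, and the derived alanate is hydroxymethylated by formaldehyde with retention of the alkene geometry.

Step 5
Reactants: 9 (2E)-5-[(tert-butyldiphenylsilyl)oxy]-3-methylpent-2-en-1-ol
Product: 10 (2E)-5-[(tert-butyldiphenylsilyl)oxy]-3-methylpent-2-en-1-yl methyl carbonate
Conditions: ClCO2Me, pyridine, CH2Cl2, 0 °C
Reagents that add atoms: methyl chloroformate, COC(=O)Cl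
Why: Acylation of the primary allylic alcohol gives the carbonate, whose ionisation by zerovalent palladium releases CO2 and methoxide, the base that deprotonates the phenol in step 6.

Step 6
Reactants: 4 5-bromo-2-{[2-(trimethylsilyl)ethoxy]methoxy}phenol; 10 (2E)-5-[(tert-butyldiphenylsilyl)oxy]-3-methylpent-2-en-1-yl methyl carbonate
Product: 11 {[(3R)-3-(5-bromo-2-{[2-(trimethylsilyl)ethoxy]methoxy}phenoxy)-3-methylpent-4-en-1-yl]oxy}(tert-butyl)diphenylsilane
Conditions: Pd2(dba)3·CHCl3 (1 mol%), (1R,2R)-N,N'-(cyclohexane-1,2-diyl)bis[2-(diphenylphosphanyl)benzamide] (3 mol%), CH2Cl2, rt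
Reagents that add atoms: none
Why: Tsuji–Trost asymmetric allylic etherification, in which ionisation gives a 1,1-disubstituted π-allylpalladium complex and the phenoxide attacks its more substituted terminus inside the chiral pocket of the C2-symmetric diphosphine, which selects the enantioface and so sets C2 as (R), while the aryl bromide is not touched by zerovalent palladium at room temperature.

Step 7
Reactants: 11 {[(3R)-3-(5-bromo-2-{[2-(trimethylsilyl)ethoxy]methoxy}phenoxy)-3-methylpent-4-en-1-yl]oxy}(tert-butyl)diphenylsilane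
Product: 13 (2R)-2-(5-bromo-2-{[2-(trimethylsilyl)ethoxy]methoxy}phenoxy)-4-[(tert-butyldiphenylsilyl)oxy]-2-methylbutanal, via secondary ozonide 12 (not isolated)
Conditions: O3, CH2Cl2, −78 °C (stopped when 11 is consumed); then PPh3, −78 °C to rt
Reagents that add atoms: ozone, [O-][O+]=O
Why: Ozonolysis with reductive work-up cleaves the only alkene, a monosubstituted vinyl group, much faster than ozone attacks the brominated arene, and the aldehyde formed has no α-hydrogen, so the stereocentre cannot epimerise.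

Step 8
Reactants: 13 (2R)-2-(5-bromo-2-{[2-(trimethylsilyl)ethoxy]methoxy}phenoxy)-4-[(tert-butyldiphenylsilyl)oxy]-2-methylbutanal
Product: 14 {[(3R)-3-(5-bromo-2-{[2-(trimethylsilyl)ethoxy]methoxy}phenoxy)-3-methylpent-4-yn-1-yl]oxy}(tert-butyl)diphenylsilane
Conditions: dimethyl (1-diazo-2-oxopropyl)phosphonate, K2CO3, MeOH, 0 °C to rt
Reagents that add atoms: dimethyl (1-diazo-2-oxopropyl)phosphonate, CC(=O)C(=[N+]=[N-])P(=O)(OC)OC
Why: Seyferth–Gilbert homologation in the Ohira–Bestmann variant, in which the diazomethylphosphonate anion made in the flask olefinates the aldehyde, loss of N2 gives an alkylidene carbene and a 1,2-hydride shift gives the terminal alkyne under conditions too mild to affect the non-enolisable stereocentre.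

Step 9
Reactants: 14 {[(3R)-3-(5-bromo-2-{[2-(trimethylsilyl)ethoxy]methoxy}phenoxy)-3-methylpent-4-yn-1-yl]oxy}(tert-butyl)diphenylsilane
Product: 15 (2R)-5-bromo-2-{2-[(tert-butyldiphenylsilyl)oxy]ethyl}-2-methyl-8-{[2-(trimethylsilyl)ethoxy]methoxy}-2H-chromene
Conditions: Ph3PAuNTf2 (2–5 mol%), CH2Cl2, 0 °C to rt, dark
Reagents that add atoms: none
Why: The cation Ph3PAu+ (monovalent gold, non-coordinating NTf2− counterion) π-coordinates the terminal alkyne, the arene attacks the terminal alkyne carbon through C4a in a Friedel–Crafts-type step, and rearomatisation with protodeauration of the vinylgold intermediate leaves the C3=C4 alkene. The closest known reaction type is the gold-catalysed intramolecular hydroarylation of aryl propargyl ethers, tertiary ones included, to 2H-chromenes. The pyran ring closes in the 6-endo-dig mode with formation of the C4–C4a bond. No stereocentre is created, and C2 stays (R) because the O1–C2 bond is not broken, unlike in the thermal propargyl Claisen sequence, which runs through an achiral ortho-quinone methide. Site selectivity on the arene is secured by the substrate, since the C8 oxygen occupies the second ortho position and the attacking carbon is activated by the ortho ether oxygen. The step needs 6-endo attack to outrun ionisation of the tertiary propargylic C–O bond and 5-exo closure, which the non-coordinating counterion, the low temperature, the gem-disubstituted C2 and the poorly nucleophilic TBDPS ether favour.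

Step 10
Reactants: 15 (2R)-5-bromo-2-{2-[(tert-butyldiphenylsilyl)oxy]ethyl}-2-methyl-8-{[2-(trimethylsilyl)ethoxy]methoxy}-2H-chromene
Product: 16 2-[(2R)-5-bromo-2-methyl-8-{[2-(trimethylsilyl)ethoxy]methoxy}-2H-chromen-2-yl]ethan-1-ol
Conditions: Bu4NF, THF, 0 °C to rt, dark; H2O
Reagents that add atoms: none
Why: Fluoride-mediated desilylation cleaves the alkyl silyl ether at room temperature, where the aryl SEM acetal, which needs heating with fluoride in a dipolar solvent, is retained.

Step 11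
Reactants: 16 2-[(2R)-5-bromo-2-methyl-8-{[2-(trimethylsilyl)ethoxy]methoxy}-2H-chromen-2-yl]ethan-1-ol
Product: 18 methyl (2E)-4-[(2R)-5-bromo-2-methyl-8-{[2-(trimethylsilyl)ethoxy]methoxy}-2H-chromen-2-yl]but-2-enoate, via β-aryloxy aldehyde 17 (not isolated)
Conditions: Dess–Martin periodinane, CH2Cl2, 0 °C to rt; then Ph3P=CHCO2Me, rt, dark
Reagents that add atoms: methyl (triphenylphosphoranylidene)acetate, COC(=O)C=P(c1ccccc1)(c1ccccc1)c1ccccc1
Why: Dess–Martin oxidation followed in the same flask by Wittig olefination with the stabilised ylide, which is (E)-selective and non-basic, so the β-aryloxy aldehyde is trapped before it can lose the phenoxide by E1cB ring opening.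

Step 12
Reactants: 18 methyl (2E)-4-[(2R)-5-bromo-2-methyl-8-{[2-(trimethylsilyl)ethoxy]methoxy}-2H-chromen-2-yl]but-2-enoate
Product: 20 (3E)-5-[(2R)-5-bromo-2-methyl-8-{[2-(trimethylsilyl)ethoxy]methoxy}-2H-chromen-2-yl]-2-methylpent-3-en-2-ol, via methyl enone 19 (not isolated)
Conditions: MeLi (3 equiv), Et2O, −78 °C, dark; H2O
Reagents that add atoms: methyllithium, [Li]C
Why: Double 1,2-addition of methyllithium to the ester through the methyl enone gives the tertiary allylic alcohol, because at −78 °C carbonyl addition is much faster than bromine–lithium exchange at C5 or deprotonation of the γ-CH2.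

Step 13
Reactants: 21 2,4-dihydroxybenzaldehyde
Product: 22 2,4-bis{[2-(trimethylsilyl)ethoxy]methoxy}benzaldehyde
Conditions: NaH, SEMCl, DMF, 0 °C to rt
Reagents that add atoms: 2-(trimethylsilyl)ethoxymethyl chloride (SEMCl), C[Si](C)(C)CCOCCl
Why: Double Williamson-type O-alkylation of the bis-phenoxide; SEM matches the C8 protecting group, so one fluoride treatment can clear all three at the end.

Step 14
Reactants: 22 2,4-bis{[2-(trimethylsilyl)ethoxy]methoxy}benzaldehyde
Product: 23 rac-1-(2,4-bis{[2-(trimethylsilyl)ethoxy]methoxy}phenyl)prop-2-en-1-ol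
Conditions: CH2=CHMgBr, THF, −78 to 0 °C; H2O
Reagents that add atoms: vinylmagnesium bromide, C=C[Mg]Br
Why: Grignard 1,2-addition to the aldehyde gives the aryl vinyl carbinol as a racemate, which is acceptable because its carbinol stereocentre is destroyed in step 15.

Step 15
Reactants: 20 (3E)-5-[(2R)-5-bromo-2-methyl-8-{[2-(trimethylsilyl)ethoxy]methoxy}-2H-chromen-2-yl]-2-methylpent-3-en-2-ol; 23 rac-1-(2,4-bis{[2-(trimethylsilyl)ethoxy]methoxy}phenyl)prop-2-en-1-ol
Product: 25 1-(2,4-bis{[2-(trimethylsilyl)ethoxy]methoxy}phenyl)-3-[(2R)-2-[(2E)-4-hydroxy-4-methylpent-2-en-1-yl]-2-methyl-8-{[2-(trimethylsilyl)ethoxy]methoxy}-2H-chromen-5-yl]propan-1-one, via enol 24 (not isolated)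
Conditions: Pd(OAc)2 (5 mol%), [HP(t-Bu)3]BF4 (10 mol%), Cy2NMe, dioxane, 80 °C, dark
Reagents that add atoms: none
Why: Mizoroki–Heck reaction of an allylic alcohol, in which oxidative addition at C5–Br, insertion of the terminal alkene with aryl transfer to its CH2 terminus and β-hydride elimination toward the carbinol carbon give the enol, which tautomerises to the saturated ketone; the monosubstituted alkene of 23 inserts much faster than the two disubstituted alkenes of 20, and light is excluded and the temperature kept moderate because 2H-chromenes can open reversibly to the ortho-quinone methide, which would scramble C2.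

Step 16
Reactants: 25 1-(2,4-bis{[2-(trimethylsilyl)ethoxy]methoxy}phenyl)-3-[(2R)-2-[(2E)-4-hydroxy-4-methylpent-2-en-1-yl]-2-methyl-8-{[2-(trimethylsilyl)ethoxy]methoxy}-2H-chromen-5-yl]propan-1-one
Product: 26 1-(2,4-dihydroxyphenyl)-3-{(2R)-8-hydroxy-2-[(2E)-4-hydroxy-4-methylpent-2-en-1-yl]-2-methyl-2H-chromen-5-yl}propan-1-one (CNP0311864.1)
Conditions: Bu4NF, DMPU, 4 Å MS, 70 °C, dark; then AcOH
Reagents that add atoms: none
Why: Fluoride-induced fragmentation of each SEM group (attack at silicon, loss of Me3SiF, ethene and formaldehyde) frees the three phenoxides under basic conditions that leave the acid-sensitive tertiary allylic alcohol and the 2H-chromene intact.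

**Compound list**

1 | 5-bromo-2-hydroxybenzaldehyde | O=Cc1cc(Br)ccc1O | starting material
2 | 5-bromo-2-{[2-(trimethylsilyl)ethoxy]methoxy}benzaldehyde | O=Cc1cc(Br)ccc1OCOCC[Si](C)(C)C | intermediate
3 | 5-bromo-2-{[2-(trimethylsilyl)ethoxy]methoxy}phenyl formate | O=COc1cc(Br)ccc1OCOCC[Si](C)(C)C | intermediate
4 | 5-bromo-2-{[2-(trimethylsilyl)ethoxy]methoxy}phenol | Oc1cc(Br)ccc1OCOCC[Si](C)(C)C | intermediate
5 | but-3-yn-1-ol | C#CCCO | starting material
6 | (but-3-yn-1-yloxy)(tert-butyl)diphenylsilane | C#CCCO[Si](c1ccccc1)(c1ccccc1)C(C)(C)C | intermediate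
7 | {(1E)-4-[(tert-butyldiphenylsilyl)oxy]-2-methylbut-1-en-1-yl}dimethylalane | C[Al](C)/C=C(\C)CCO[Si](c1ccccc1)(c1ccccc1)C(C)(C)C | intermediate
8 | lithium butyl{(1E)-4-[(tert-butyldiphenylsilyl)oxy]-2-methylbut-1-en-1-yl}dimethylalanate | [Li+].CCCC[Al-](C)(C)/C=C(\C)CCO[Si](c1ccccc1)(c1ccccc1)C(C)(C)C | intermediate
9 | (2E)-5-[(tert-butyldiphenylsilyl)oxy]-3-methylpent-2-en-1-ol | OC/C=C(\C)CCO[Si](c1ccccc1)(c1ccccc1)C(C)(C)C | intermediate
10 | (2E)-5-[(tert-butyldiphenylsilyl)oxy]-3-methylpent-2-en-1-yl methyl carbonate | COC(=O)OC/C=C(\C)CCO[Si](c1ccccc1)(c1ccccc1)C(C)(C)C | intermediate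
11 | {[(3R)-3-(5-bromo-2-{[2-(trimethylsilyl)ethoxy]methoxy}phenoxy)-3-methylpent-4-en-1-yl]oxy}(tert-butyl)diphenylsilane | CC(C)(C)[Si](c1ccccc1)(c1ccccc1)OCC[C@](Oc1cc(Br)ccc1OCOCC[Si](C)(C)C)(C)C=C | intermediate
12 | secondary ozonide of 11: {[(3R)-3-(5-bromo-2-{[2-(trimethylsilyl)ethoxy]methoxy}phenoxy)-3-(1,2,4-trioxolan-3-yl)butyl]oxy}(tert-butyl)diphenylsilane, mixture at the trioxolane carbon | CC(C)(C)[Si](c1ccccc1)(c1ccccc1)OCC[C@](Oc1cc(Br)ccc1OCOCC[Si](C)(C)C)(C)C1OCOO1 | intermediate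
13 | (2R)-2-(5-bromo-2-{[2-(trimethylsilyl)ethoxy]methoxy}phenoxy)-4-[(tert-butyldiphenylsilyl)oxy]-2-methylbutanal | CC(C)(C)[Si](c1ccccc1)(c1ccccc1)OCC[C@](Oc1cc(Br)ccc1OCOCC[Si](C)(C)C)(C)C=O | intermediate
14 | {[(3R)-3-(5-bromo-2-{[2-(trimethylsilyl)ethoxy]methoxy}phenoxy)-3-methylpent-4-yn-1-yl]oxy}(tert-butyl)diphenylsilane | CC(C)(C)[Si](c1ccccc1)(c1ccccc1)OCC[C@](Oc1cc(Br)ccc1OCOCC[Si](C)(C)C)(C)C#C | intermediate
15 | (2R)-5-bromo-2-{2-[(tert-butyldiphenylsilyl)oxy]ethyl}-2-methyl-8-{[2-(trimethylsilyl)ethoxy]methoxy}-2H-chromene | CC(C)(C)[Si](c1ccccc1)(c1ccccc1)OCC[C@]1(C)C=Cc2c(Br)ccc(OCOCC[Si](C)(C)C)c2O1 | intermediate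
16 | 2-[(2R)-5-bromo-2-methyl-8-{[2-(trimethylsilyl)ethoxy]methoxy}-2H-chromen-2-yl]ethan-1-ol | OCC[C@]1(C)C=Cc2c(Br)ccc(OCOCC[Si](C)(C)C)c2O1 | intermediate
17 | [(2R)-5-bromo-2-methyl-8-{[2-(trimethylsilyl)ethoxy]methoxy}-2H-chromen-2-yl]acetaldehyde | O=CC[C@]1(C)C=Cc2c(Br)ccc(OCOCC[Si](C)(C)C)c2O1 | intermediate
18 | methyl (2E)-4-[(2R)-5-bromo-2-methyl-8-{[2-(trimethylsilyl)ethoxy]methoxy}-2H-chromen-2-yl]but-2-enoate | COC(=O)/C=C/C[C@]1(C)C=Cc2c(Br)ccc(OCOCC[Si](C)(C)C)c2O1 | intermediate
19 | (3E)-5-[(2R)-5-bromo-2-methyl-8-{[2-(trimethylsilyl)ethoxy]methoxy}-2H-chromen-2-yl]pent-3-en-2-one | CC(=O)/C=C/C[C@]1(C)C=Cc2c(Br)ccc(OCOCC[Si](C)(C)C)c2O1 | intermediate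
20 | (3E)-5-[(2R)-5-bromo-2-methyl-8-{[2-(trimethylsilyl)ethoxy]methoxy}-2H-chromen-2-yl]-2-methylpent-3-en-2-ol | CC(C)(O)/C=C/C[C@]1(C)C=Cc2c(Br)ccc(OCOCC[Si](C)(C)C)c2O1 | intermediate
21 | 2,4-dihydroxybenzaldehyde | O=Cc1ccc(O)cc1O | starting material
22 | 2,4-bis{[2-(trimethylsilyl)ethoxy]methoxy}benzaldehyde | O=Cc1ccc(OCOCC[Si](C)(C)C)cc1OCOCC[Si](C)(C)C | intermediate
23 | rac-1-(2,4-bis{[2-(trimethylsilyl)ethoxy]methoxy}phenyl)prop-2-en-1-ol | C=CC(O)c1ccc(OCOCC[Si](C)(C)C)cc1OCOCC[Si](C)(C)C | intermediate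
24 | enol tautomer of 25: 1-(2,4-bis{[2-(trimethylsilyl)ethoxy]methoxy}phenyl)-3-[(2R)-2-[(2E)-4-hydroxy-4-methylpent-2-en-1-yl]-2-methyl-8-{[2-(trimethylsilyl)ethoxy]methoxy}-2H-chromen-5-yl]prop-1-en-1-ol, enol geometry not defined | CC(C)(O)/C=C/C[C@]1(C)C=Cc2c(CC=C(O)c3ccc(OCOCC[Si](C)(C)C)cc3OCOCC[Si](C)(C)C)ccc(OCOCC[Si](C)(C)C)c2O1 | intermediate
25 | 1-(2,4-bis{[2-(trimethylsilyl)ethoxy]methoxy}phenyl)-3-[(2R)-2-[(2E)-4-hydroxy-4-methylpent-2-en-1-yl]-2-methyl-8-{[2-(trimethylsilyl)ethoxy]methoxy}-2H-chromen-5-yl]propan-1-one | CC(C)(O)/C=C/C[C@]1(C)C=Cc2c(CCC(=O)c3ccc(OCOCC[Si](C)(C)C)cc3OCOCC[Si](C)(C)C)ccc(OCOCC[Si](C)(C)C)c2O1 | intermediate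
26 | 1-(2,4-dihydroxyphenyl)-3-{(2R)-8-hydroxy-2-[(2E)-4-hydroxy-4-methylpent-2-en-1-yl]-2-methyl-2H-chromen-5-yl}propan-1-one | CC(C)(O)/C=C/C[C@]1(C)C=Cc2c(CCC(=O)c3ccc(O)cc3O)ccc(O)c2O1 | target

**Step count and risks**

Total step count: 16. Longest linear sequence: 12 steps (steps 3 to 12, then 15 and 16, from but-3-yn-1-ol).

Steps most likely to fail:

1. Step 9. Gold may ionise the tertiary propargylic C–O bond, which would cost the aryl ether and erode the C2 configuration. The ring may also close 5-exo, or attack by the bromine-flanked C4a may be too slow. Fallback by ring-closing metathesis, setting out from 11 and coming back at 15: deprotonation of 11 with LiN(i-Pr)2 (THF, −78 °C) at the ring position flanked by the ether oxygen and bromine, followed by DMF, would give 6-bromo-2-({(3R)-5-[(tert-butyldiphenylsilyl)oxy]-3-methylpent-1-en-3-yl}oxy)-3-{[2-(trimethylsilyl)ethoxy]methoxy}benzaldehyde F1. Wittig methylenation (Ph3P=CH2, THF, 0 °C) would give the styrene {[(3R)-3-(3-bromo-2-ethenyl-6-{[2-(trimethylsilyl)ethoxy]methoxy}phenoxy)-3-methylpent-4-en-1-yl]oxy}(tert-butyl)diphenylsilane F2. Ring-closing metathesis with the second-generation Grubbs catalyst (CH2Cl2, 40 °C) would then form the C3=C4 bond with loss of ethene and give 15, again without touching the O1–C2 bond.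

2. Step 6. The phenoxide may attack the unsubstituted allyl terminus and give the linear ether, the branched ether may re-ionise and equilibrate to the linear one, or the ligand may discriminate the faces of the (E)-configured π-allyl complex only moderately. Fallback with the stereocentre set by reagent-controlled epoxidation, setting out from 9 and coming back at 14 (steps 5 to 8 are bypassed): Sharpless asymmetric epoxidation of 9 (Ti(O-i-Pr)4, D-(−)-diethyl tartrate, t-BuOOH, 4 Å MS, CH2Cl2, −20 °C) would give [(2R,3R)-3-{2-[(tert-butyldiphenylsilyl)oxy]ethyl}-3-methyloxiran-2-yl]methanol F3. Appel chlorination (PPh3, CCl4) would give (2S,3R)-2-(chloromethyl)-3-{2-[(tert-butyldiphenylsilyl)oxy]ethyl}-3-methyloxirane F4. n-BuLi (3 equiv, THF, −30 °C) would bring about the eliminative epoxide opening to (3R)-5-[(tert-butyldiphenylsilyl)oxy]-3-methylpent-1-yn-3-ol F5, the C–O bond at the stereocentre staying intact. SNAr of its sodium alkoxide (NaH, DMF, 0 °C to rt) on purchased 4-bromo-2-fluorobenzaldehyde F6 would give 4-bromo-2-({(3R)-5-[(tert-butyldiphenylsilyl)oxy]-3-methylpent-1-yn-3-yl}oxy)benzaldehyde F7. Baeyer–Villiger oxidation (mCPBA, CH2Cl2) to 4-bromo-2-({(3R)-5-[(tert-butyldiphenylsilyl)oxy]-3-methylpent-1-yn-3-yl}oxy)phenyl formate F8 and methanolysis (K2CO3, MeOH) would give 4-bromo-2-({(3R)-5-[(tert-butyldiphenylsilyl)oxy]-3-methylpent-1-yn-3-yl}oxy)phenol F9. SEMCl with i-Pr2NEt would then give 14.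

3. Step 15. Oxidative addition into the electron-rich, ortho-substituted C5–Br bond may lag, β-hydride elimination may go toward the benzylic CH2 instead of the carbinol, or palladium hydride may isomerise 23 to the ethyl ketone before it couples. Fallback through the chalcone, setting out from 20 and 23 and coming back at 25: oxidation of 23 with MnO2 (CH2Cl2, rt) would give 1-(2,4-bis{[2-(trimethylsilyl)ethoxy]methoxy}phenyl)prop-2-en-1-one F10. Mizoroki–Heck reaction of 20 with this electron-poor alkene (same catalyst system) would give, as the only possible elimination product, (2E)-1-(2,4-bis{[2-(trimethylsilyl)ethoxy]methoxy}phenyl)-3-[(2R)-2-[(2E)-4-hydroxy-4-methylpent-2-en-1-yl]-2-methyl-8-{[2-(trimethylsilyl)ethoxy]methoxy}-2H-chromen-5-yl]prop-2-en-1-one F11. Conjugate reduction with [(Ph3P)CuH]6 (toluene, rt) would reduce only the enone C=C and give 25.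

**Further compounds**

F1 | step 9 | 6-bromo-2-({(3R)-5-[(tert-butyldiphenylsilyl)oxy]-3-methylpent-1-en-3-yl}oxy)-3-{[2-(trimethylsilyl)ethoxy]methoxy}benzaldehyde | CC(C)(C)[Si](c1ccccc1)(c1ccccc1)OCC[C@](Oc1c(C=O)c(Br)ccc1OCOCC[Si](C)(C)C)(C)C=C
F2 | step 9 | {[(3R)-3-(3-bromo-2-ethenyl-6-{[2-(trimethylsilyl)ethoxy]methoxy}phenoxy)-3-methylpent-4-en-1-yl]oxy}(tert-butyl)diphenylsilane | CC(C)(C)[Si](c1ccccc1)(c1ccccc1)OCC[C@](Oc1c(C=C)c(Br)ccc1OCOCC[Si](C)(C)C)(C)C=C
F3 | step 6 | [(2R,3R)-3-{2-[(tert-butyldiphenylsilyl)oxy]ethyl}-3-methyloxiran-2-yl]methanol | OC[C@H]1O[C@]1(C)CCO[Si](c1ccccc1)(c1ccccc1)C(C)(C)C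
F4 | step 6 | (2S,3R)-2-(chloromethyl)-3-{2-[(tert-butyldiphenylsilyl)oxy]ethyl}-3-methyloxirane | ClC[C@H]1O[C@]1(C)CCO[Si](c1ccccc1)(c1ccccc1)C(C)(C)C
F5 | step 6 | (3R)-5-[(tert-butyldiphenylsilyl)oxy]-3-methylpent-1-yn-3-ol | CC(C)(C)[Si](c1ccccc1)(c1ccccc1)OCC[C@](O)(C)C#C
F6 | step 6 | 4-bromo-2-fluorobenzaldehyde (purchased) | O=Cc1ccc(Br)cc1F
F7 | step 6 | 4-bromo-2-({(3R)-5-[(tert-butyldiphenylsilyl)oxy]-3-methylpent-1-yn-3-yl}oxy)benzaldehyde | CC(C)(C)[Si](c1ccccc1)(c1ccccc1)OCC[C@](Oc1cc(Br)ccc1C=O)(C)C#C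
F8 | step 6 | 4-bromo-2-({(3R)-5-[(tert-butyldiphenylsilyl)oxy]-3-methylpent-1-yn-3-yl}oxy)phenyl formate | CC(C)(C)[Si](c1ccccc1)(c1ccccc1)OCC[C@](Oc1cc(Br)ccc1OC=O)(C)C#C
F9 | step 6 | 4-bromo-2-({(3R)-5-[(tert-butyldiphenylsilyl)oxy]-3-methylpent-1-yn-3-yl}oxy)phenol | CC(C)(C)[Si](c1ccccc1)(c1ccccc1)OCC[C@](Oc1cc(Br)ccc1O)(C)C#C
F10 | step 15 | 1-(2,4-bis{[2-(trimethylsilyl)ethoxy]methoxy}phenyl)prop-2-en-1-one | C=CC(=O)c1ccc(OCOCC[Si](C)(C)C)cc1OCOCC[Si](C)(C)C
F11 | step 15 | (2E)-1-(2,4-bis{[2-(trimethylsilyl)ethoxy]methoxy}phenyl)-3-[(2R)-2-[(2E)-4-hydroxy-4-methylpent-2-en-1-yl]-2-methyl-8-{[2-(trimethylsilyl)ethoxy]methoxy}-2H-chromen-5-yl]prop-2-en-1-one | CC(C)(O)/C=C/C[C@]1(C)C=Cc2c(/C=C/C(=O)c3ccc(OCOCC[Si](C)(C)C)cc3OCOCC[Si](C)(C)C)ccc(OCOCC[Si](C)(C)C)c2O1
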